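We read each flask at 80 s, so what we want is the J still standing at that moment.

    L + E → J + D (k1 = 64 M⁻¹ s⁻¹, Ea1 = 50.0 kJ mol⁻¹)
    J ⇌ G (K2 = 1.2, k2 = 0.076 s⁻¹, Ea2 = 89.0 kJ mol⁻¹, ΔH2 = 29.0 kJ mol⁻¹)
    J ⇌ Q (K3 = 67, k3 = 0.0033 s⁻¹, Ea3 = 93.0 kJ mol⁻¹, ΔH3 = −35.0 kJ mol⁻¹)
    G ⇌ Z (K4 = 0.43, k4 = 0.0089 s⁻¹, Ea4 = 94.0 kJ mol⁻¹, ΔH4 = 41.0 kJ mol⁻¹)
    J → X (k5 = 0.020 s⁻¹, Ea5 = 77.0 kJ mol⁻¹)
    (constants at 35 °C)

the same everywhere: L 0.0050 M; E 9.00 mM; time 80 s
- south: temperature 20 °C
- south-west: temperature 35 °C
- west: temperature 50 °C

- constants are those at 35 °C; use the activation energies and enthalpies for any other temperature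

* which flask leads in amount of J, in percent of the L charged ("all alike" within 1.5 percentage points) (south / south-west / west / all alike)
* how much J is there at the end, in percent of the L charged: south
* how much J is there at the end, in percent of the L charged: south-west
* how much J is there at the end, in percent of the L charged: west

L is charged below E, so L is the limiting reagent, and we write its balance: charged L stands as L, J, G, Q, Z or X. E goes one for one with L, so once L has reacted E stands at 44.4 % of its own charge. L goes fast. At full E its half-life in south is 3.27 s, short against the reading, so we start the balance with the charge in J.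

But J does not stay. In south, J ⇌ G relaxes with a half-life of 21.7 s, shorter than the reading. So J and G act as one pool, and J holds the share 1/(1 + K), where K is the equilibrium constant of J ⇌ G at the flask's temperature. In south K is 0.672, so J's share is 59.8 %.

The pool leaks through J, to X with constant kX and to Q with constant kQ. At 35 °C the constant of J ⇌ Q is 67, far above one, so we count that leak as one-way. In south, the equilibrium constant of G ⇌ Z is 0.190, below one, so Z can hold a small part of G there, and we leave Z out. We leave it out in south-west and west as well, but there that constant is larger, 0.43 and 0.904, so those two figures are rougher.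

In south kX is 0.00430 s⁻¹ and kQ is 5.15 × 10⁻⁴ s⁻¹. The time in which these leaks halve the pool is then ln(2)(1 + K)/(kX + kQ), the pool half-life τ, here 241 s.

J at the reading is its share of what the pool keeps. That gives 47.5 % in south. With their own constants, south-west gives 19.5 % and west 2.45 %.

The forecast names south as leader, with 46 %, 17 % and 3.2 %, in south, south-west and west. Its ground: “the coolest flask keeps the most J”. Our figures stand above it in south and south-west, and below it in west.

south leads with 46.6 %; south-west gives 15.2 % and west 3.37 %. At 80.0 s, south holds G at 28.9 % and X at 20.3 %. Now τ runs on from that reading. South held to 800 s has 720 s more, which is 2.99 pool half-lives, so J should fall from 46.6 % to 5.88 %. South at 800 s reads 6.49 %.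

(The constants used here are those of an exercise; the result is computed.)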